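**Retrosynthetic overview**
1. Target ⇐ para-Claisen rearrangement of the allyl ether of the central phenol (delivers the ring allyl group, frees the OH) ⇐ removal of a C9 ketone.
2. C4 quaternary ether ⇐ C4–CH3 bond by methyl-for-benzotriazole substitution on a ring-A N,O-acetal that already carries the complete aryloxy group.
3. Ring A ⇐ C4–C5 bond by conjugate addition of a benzotriazole-stabilised α-aryloxy carbanion (acyl-anion equivalent of 4-chlorobutanal) to the enone β-carbon of carvone hydrate, then C10–C1 enolate alkylation in the same flask.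
4. Ring B with C7 and the hydroxyisopropyl group comes from (S)-carvone; ring order: B (chiral pool), then A (annulation); both arenes are bought.
5. Carbanion precursor ⇐ pyrogallol, allyl bromide, 1-allyl-4-bromobenzene, 1-(chloromethyl)benzotriazole, 1-bromo-3-chloropropane.

Assumption: the SMILES is taken literally, i.e. a cis-fused decalin, (4R,5S,7R,10R), with H-5, CH3-10, CH3-4 and the C7 side chain on one face (β) and the aryloxy group on the other (α).

Numbering: decalin carbons carry eudesmane numbers. Ring A is C1–C5 plus C10 (C4 bears the aryloxy group; C5 and C10 are the fusion carbons; C10 bears the angular methyl). Ring B is C5–C10 (C7 bears the side chain; C9 is next to C10).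

**Route**

Step 1
Reactants: 1 (S)-(+)-carvone
Product: 2 (S)-5-(2-hydroxypropan-2-yl)-2-methylcyclohex-2-en-1-one (carvone hydrate)
Conditions: 50% aq. H2SO4, 0 °C → rt, 24 h
Reagents that add atoms: water (O)
Why: Markovnikov acid-catalysed hydration of the 1,1-disubstituted isopropenyl alkene through the tertiary cation, which leaves the conjugated enone and the existing stereocentre (future C7) untouched.

Step 2
Reactants: 3 pyrogallol; 4 allyl bromide
Product: 5 2-(allyloxy)benzene-1,3-diol
Conditions: NaHCO3 (1.1 equiv), DMF, 40 °C, N2; 3 in 1.5-fold excess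
Reagents that add atoms: none
Why: Williamson O-alkylation in which the weak base ionises only the most acidic hydroxyl, the central one, whose phenoxide is held by two flanking O–H hydrogen bonds (the selectivity known from 4-O-alkylation of gallates); no stereocentre is formed.

Step 3
Reactants: 5 2-(allyloxy)benzene-1,3-diol; 6 1-allyl-4-bromobenzene
Product: 7 2-(allyloxy)-3-(4-allylphenoxy)phenol
Conditions: CuI (10 mol %), picolinic acid (20 mol %), K3PO4, DMSO, 90 °C; 5 in 2.5-fold excess
Reagents that add atoms: none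
Why: Ullmann-type copper-catalysed diaryl ether synthesis on a diol whose two hydroxyls are equivalent, the excess of 5 holding the coupling at the mono-ether; no stereocentre is formed.

Step 4
Reactants: 7 2-(allyloxy)-3-(4-allylphenoxy)phenol; 8 1-(chloromethyl)-1H-benzotriazole
Product: 9 1-{[2-(allyloxy)-3-(4-allylphenoxy)phenoxy]methyl}-1H-benzotriazole
Conditions: K2CO3, DMF, 50 °C
Reagents that add atoms: none
Why: O-alkylation of the phenoxide by the aminal-type chloride (SN2 with iminium character) gives the benzotriazolylmethyl aryl ether; no stereocentre is formed.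

Step 5
Reactants: 9 1-{[2-(allyloxy)-3-(4-allylphenoxy)phenoxy]methyl}-1H-benzotriazole; 10 1-bromo-3-chloropropane
Product: 12 1-{1-[2-(allyloxy)-3-(4-allylphenoxy)phenoxy]-4-chlorobutyl}-1H-benzotriazole (racemic), via lithiated ether 11 (not isolated)
Conditions: n-BuLi (1.05 equiv), THF, −78 °C; then 10, −78 → −20 °C
Reagents that add atoms: none
Why: the CH2 flanked by benzotriazole nitrogen and oxygen is the most acidic C–H, and its lithio derivative is alkylated by SN2 at the C–Br end of 10 only; the new centre is racemic and is erased in step 7.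

Step 6
Reactants: 12 1-{1-[2-(allyloxy)-3-(4-allylphenoxy)phenoxy]-4-chlorobutyl}-1H-benzotriazole; 2 carvone hydrate
Product: 16 (5S,7S,10S)-4-[2-(allyloxy)-3-(4-allylphenoxy)phenoxy]-4-(1H-benzotriazol-1-yl)-7-(2-hydroxypropan-2-yl)-10-methyl-cis-decalin-9-one (both C4 epimers), via lithiated acetal 13 (not isolated), via lithium alkoxide 14 (not isolated), via adduct enolate 15 (not isolated)
Conditions: 12, LiN(i-Pr)2 (1.05 equiv), THF–DMPU, −78 °C; then 2 pre-treated with LiN(i-Pr)2 (1.0 equiv, THF, −78 °C); −78 → −30 °C, 2 h; then 45 °C, 8 h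
Reagents that add atoms: none
Why: Michael-initiated ring closure in which the benzotriazole-stabilised α-aryloxy carbanion 13 (an acyl-anion equivalent, so the normally electrophilic C4 is the nucleophile) adds 1,4 to the enone by axial attack anti to the equatorial C7 side chain (5,7-trans, as in cuprate additions to carvone), and the regiospecific C9–C10 enolate is then alkylated by the tethered chloride on the face that carries the tether (6-exo-tet), which fixes the cis ring fusion and the β angular methyl, while C4 remains an inconsequential N,O-acetal epimer pair.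

Step 7
Reactants: 16 benzotriazolyl N,O-acetal ketone
Product: 17 (4R,5S,7S,10S)-4-[2-(allyloxy)-3-(4-allylphenoxy)phenoxy]-7-(2-hydroxypropan-2-yl)-4,10-dimethyl-cis-decalin-9-one
Conditions: Me3Al (3 equiv), toluene–CH2Cl2, −78 → 0 °C
Reagents that add atoms: trimethylaluminium (C[Al](C)C)
Why: benzotriazole displacement on an N,O-acetal by an organoaluminium reagent, in which Me3Al ionises the C4–N bond to a ring-A aryloxocarbenium ion and transfers methyl to its equatorial (β) face in the cis-decalin conformer that keeps the C7 side chain equatorial, the axial (α) face being blocked 1,3-diaxially by C9, so both C4 epimers of 16 converge on the 4α-aryloxy-4β-methyl (4R) ether while the hindered α-quaternary ketone is left alone at low temperature.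

Step 8
Reactants: 17 methyl ether ketone
Product: 19 2-{(4R,5S,7R,10R)-4-[2-(allyloxy)-3-(4-allylphenoxy)phenoxy]-4,10-dimethyl-cis-decalin-7-yl}propan-2-ol, via tosylhydrazone 18 (not isolated)
Conditions: TsNHNH2, EtOH, 75 °C; then catecholborane, CHCl3, 0 °C; NaOAc·3H2O, 60 °C
Reagents that add atoms: none
Why: Caglioti–Kabalka reductive deoxygenation (hydride addition to the tosylhydrazone C=N, then loss of sulfinate and N2 from the diazene) turns C9 into CH2 under neutral conditions that spare the allyl groups and the tertiary ether, and no stereocentre is touched because C10 is quaternary and C5 is not enolisable.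

Step 9
Reactants: 19 allyl ether
Product: 22 2-{(4R,5S,7R,10R)-4-[5-allyl-3-(4-allylphenoxy)-2-hydroxyphenoxy]-4,10-dimethyl-cis-decalin-7-yl}propan-2-ol (target), via ortho-dienone 20 (not isolated), via para-dienone 21 (not isolated)
Conditions: N,N-diethylaniline, 190 °C, sealed tube, Ar
Reagents that add atoms: none
Why: aromatic para-Claisen rearrangement in which both ortho positions of the allyl ether carry oxygen, so the ortho-dienone from the first [3,3] shift cannot enolise and hands the allyl group on by a Cope [3,3] shift to the free para position, after which tautomerisation gives the 4-allylphenol with the central hydroxyl free; no stereocentre is touched.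

**Compound list**
1 | (S)-(+)-carvone | CC1=CC[C@@H](CC1=O)C(C)=C | starting material
2 | (S)-5-(2-hydroxypropan-2-yl)-2-methylcyclohex-2-en-1-one (carvone hydrate) | CC1=CC[C@@H](CC1=O)C(C)(C)O | intermediate
3 | pyrogallol | Oc1cccc(O)c1O | starting material
4 | allyl bromide | C=CCBr | starting material
5 | 2-(allyloxy)benzene-1,3-diol | C=CCOc1c(O)cccc1O | intermediate
6 | 1-allyl-4-bromobenzene | C=CCc1ccc(Br)cc1 | starting material
7 | 2-(allyloxy)-3-(4-allylphenoxy)phenol | C=CCOc1c(O)cccc1Oc1ccc(CC=C)cc1 | intermediate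
8 | 1-(chloromethyl)-1H-benzotriazole | ClCn1nnc2ccccc12 | starting material
9 | 1-{[2-(allyloxy)-3-(4-allylphenoxy)phenoxy]methyl}-1H-benzotriazole | C=CCOc1c(OCn2nnc3ccccc23)cccc1Oc1ccc(CC=C)cc1 | intermediate
10 | 1-bromo-3-chloropropane | ClCCCBr | starting material
11 | lithio derivative of 9 (carbanion at the O–CH–N carbon) | [Li+].C=CCOc1c(O[CH-]n2nnc3ccccc23)cccc1Oc1ccc(CC=C)cc1 | intermediate
12 | 1-{1-[2-(allyloxy)-3-(4-allylphenoxy)phenoxy]-4-chlorobutyl}-1H-benzotriazole (racemic) | C=CCOc1c(OC(CCCCl)n2nnc3ccccc23)cccc1Oc1ccc(CC=C)cc1 | intermediate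
13 | lithio derivative of 12 (tertiary carbanion at the O–C–N carbon) | [Li+].C=CCOc1c(O[C-](CCCCl)n2nnc3ccccc23)cccc1Oc1ccc(CC=C)cc1 | intermediate
14 | lithium alkoxide of 2 | [Li+].CC1=CC[C@@H](CC1=O)C(C)(C)[O-] | intermediate
15 | dilithium enolate–alkoxide of the conjugate adduct (5S,7S; C4 epimers) | [Li+].[Li+].C=CCOc1c(OC(CCCCl)(n2nnc3ccccc23)[C@H]2C[C@H](C(C)(C)[O-])CC([O-])=C2C)cccc1Oc1ccc(CC=C)cc1 | intermediate
16 | (5S,7S,10S)-4-[2-(allyloxy)-3-(4-allylphenoxy)phenoxy]-4-(1H-benzotriazol-1-yl)-7-(2-hydroxypropan-2-yl)-10-methyl-cis-decalin-9-one (C4 epimers) | C=CCc1ccc(Oc2cccc(OC3(n5nnc6ccccc56)CCC[C@]4(C)C(=O)C[C@@H](C(C)(C)O)C[C@@H]43)c2OCC=C)cc1 | intermediate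
17 | (4R,5S,7S,10S)-4-[2-(allyloxy)-3-(4-allylphenoxy)phenoxy]-7-(2-hydroxypropan-2-yl)-4,10-dimethyl-cis-decalin-9-one | C=CCc1ccc(Oc2cccc(O[C@]3(C)CCC[C@]4(C)C(=O)C[C@@H](C(C)(C)O)C[C@@H]43)c2OCC=C)cc1 | intermediate
18 | C9 tosylhydrazone of 17 | C=CCc1ccc(Oc2cccc(O[C@]3(C)CCC[C@]4(C)C(=NNS(=O)(=O)c5ccc(C)cc5)C[C@@H](C(C)(C)O)C[C@@H]43)c2OCC=C)cc1 | intermediate
19 | 2-{(4R,5S,7R,10R)-4-[2-(allyloxy)-3-(4-allylphenoxy)phenoxy]-4,10-dimethyl-cis-decalin-7-yl}propan-2-ol | C=CCc1ccc(Oc2cccc(O[C@]3(C)CCC[C@]4(C)CC[C@@H](C(C)(C)O)C[C@@H]43)c2OCC=C)cc1 | intermediate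
20 | ortho-dienone: 6-allyl-6-(4-allylphenoxy)-2-(terpenyloxy)cyclohexa-2,4-dien-1-one | O=C1C(O[C@]3(C)CCC[C@]4(C)CC[C@@H](C(C)(C)O)C[C@@H]43)=CC=CC1(CC=C)Oc1ccc(CC=C)cc1 | intermediate
21 | para-dienone: 4-allyl-2-(4-allylphenoxy)-6-(terpenyloxy)cyclohexa-2,5-dien-1-one | O=C1C(O[C@]3(C)CCC[C@]4(C)CC[C@@H](C(C)(C)O)C[C@@H]43)=CC(CC=C)C=C1Oc1ccc(CC=C)cc1 | intermediate
22 | 2-{(4R,5S,7R,10R)-4-[5-allyl-3-(4-allylphenoxy)-2-hydroxyphenoxy]-4,10-dimethyl-cis-decalin-7-yl}propan-2-ol | C=CCc1ccc(Oc2cc(CC=C)cc(O[C@]3(C)CCC[C@]4(C)CC[C@@H](C(C)(C)O)C[C@@H]43)c2O)cc1 | target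

**Step count and risks**

Total step count: 9. Longest linear sequence: 8 (steps 2–9, from pyrogallol); the carvone branch (step 1) joins at step 6.

The three steps most likely to fail:

1. The annulation of step 6. The hindered tertiary carbanion 13 may add 1,2, deprotonate the enone, or close on its own chloride to a cyclobutane before it meets 14. The fallback sets out from 7 and makes the same C4–C5 bond with a radical. Acylation of 7 with 4-chlorobutanoyl chloride (Et3N, CH2Cl2, 0 °C) gives the aryl 4-chlorobutanoate F1. Methylenation with Cp2TiMe2 (toluene, 65 °C) gives the 2-aryloxy-1-alkene F2. Hydrogen-atom-transfer coupling of F2 with 2 (Fe(acac)3, PhSiH3, EtOH, 60 °C) generates the tertiary α-aryloxy radical, which adds to C5 anti to the side chain and gives the chloro ketone F3. KOt-Bu in t-BuOH–THF then closes ring A, and the route is rejoined at 17. This variant does not control C4, so 17 must be separated from its C4 epimer there.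

2. The methyl transfer of step 7. The aryloxocarbenium ion may lose a proton instead of accepting methyl, or Me3Al may attack the C9 ketone. The fallback sets out from 16. TMSOTf and 2,6-lutidine (CH2Cl2, −78 °C, then K2CO3 in MeOH) eliminate benzotriazole on purpose to the ring-A aryl enol ether F4. Iron-hydride hydromethylation (Fe(acac)3, PhSiH3, formaldehyde 2,4,6-triisopropylbenzenesulfonylhydrazone, THF–MeOH) adds H to C3 and traps the cyclic C4 radical on its equatorial face as the sulfonylhydrazide F5. Warming F5 in MeOH (60 °C) expels the sulfinic acid and N2 and leaves the C4 methyl group; the route is rejoined at 17.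

3. The para-Claisen rearrangement of step 9. At 190 °C the tertiary alkyl aryl ether may eliminate, helped by the phenol that the reaction itself produces. The fallback sets out from 19. Pd(PPh3)4 and morpholine (THF, rt) remove the O-allyl group to give the phenol F6. NBS (CH2Cl2, −78 °C) brominates para to the free hydroxyl, the only strongly activated open position, to give the bromophenol F7. Stille coupling of F7 with allyltributylstannane (Pd(PPh3)4, CsF, dioxane, 90 °C) installs the allyl group and arrives at 22.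

Further compounds
F1 | step 6 | 2-(allyloxy)-3-(4-allylphenoxy)phenyl 4-chlorobutanoate | C=CCOc1c(OC(=O)CCCCl)cccc1Oc1ccc(CC=C)cc1
F2 | step 6 | 2-(allyloxy)-1-(4-allylphenoxy)-3-[(5-chloropent-1-en-2-yl)oxy]benzene | C=CCOc1c(OC(=C)CCCCl)cccc1Oc1ccc(CC=C)cc1
F3 | step 6 | (3S,5S)-3-{2-[2-(allyloxy)-3-(4-allylphenoxy)phenoxy]-5-chloropentan-2-yl}-5-(2-hydroxypropan-2-yl)-2-methylcyclohexan-1-one (epimers at C2 and at the ether carbon) | C=CCOc1c(OC(C)(CCCCl)[C@H]2C[C@H](C(C)(C)O)CC(=O)C2C)cccc1Oc1ccc(CC=C)cc1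
F4 | step 7 | (5S,7S,10S)-4-[2-(allyloxy)-3-(4-allylphenoxy)phenoxy]-7-(2-hydroxypropan-2-yl)-10-methyl-cis-decal-3-en-9-one | C=CCc1ccc(Oc2cccc(OC3=CCC[C@]4(C)C(=O)C[C@@H](C(C)(C)O)C[C@@H]43)c2OCC=C)cc1
F5 | step 7 | N'-{[(4R,5S,7S,10S)-4-aryloxy-7-(2-hydroxypropan-2-yl)-10-methyl-9-oxo-cis-decalin-4-yl]methyl}-2,4,6-triisopropylbenzenesulfonohydrazide (aryloxy as in 17) | C=CCc1ccc(Oc2cccc(O[C@]3(CNNS(=O)(=O)c5c(C(C)C)cc(C(C)C)cc5C(C)C)CCC[C@]4(C)C(=O)C[C@@H](C(C)(C)O)C[C@@H]43)c2OCC=C)cc1
F6 | step 9 | 2-{(4R,5S,7R,10R)-4-[3-(4-allylphenoxy)-2-hydroxyphenoxy]-4,10-dimethyl-cis-decalin-7-yl}propan-2-ol | C=CCc1ccc(Oc2cccc(O[C@]3(C)CCC[C@]4(C)CC[C@@H](C(C)(C)O)C[C@@H]43)c2O)cc1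
F7 | step 9 | 2-{(4R,5S,7R,10R)-4-[3-(4-allylphenoxy)-5-bromo-2-hydroxyphenoxy]-4,10-dimethyl-cis-decalin-7-yl}propan-2-ol | C=CCc1ccc(Oc2cc(Br)cc(O[C@]3(C)CCC[C@]4(C)CC[C@@H](C(C)(C)O)C[C@@H]43)c2O)cc1
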